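## Retrosynthetic overview

1. Feature: in ring A (O1, C2–CH3, C3–CHO, C4–CH2CO2R, C5–CO2Me, C6H=) the formyl carbon on C3 and the enol-ether carbon C6 are the two ends of a 1,5-dialdehyde (OHC–C3–C4–C5–C6HO). Its central bond C3–C4 can be read as a former alkene, which is the retron of a de Mayo reaction.
2. Late disconnections: first the phenethyl ester (Mitsunobu; arene ring B is bought with hydroxytyrosol). Then O1–C6 is exchanged for O1–C8 of a δ-lactone (ring L: O1, C2, C3, C4, arm CH2 = C7, arm carbonyl = C8); this is the "ring switch".
3. Key disconnection: C4–C5 and C3–CHO, leading back to (S)-6-methyl-3,6-dihydro-2H-pyran-2-one and the enol of methyl diformylacetate ([2+2] photocycloaddition, then retro-aldol).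
4. The lactone comes from (S)-but-3-en-2-ol and but-3-enoic acid (esterification, ring-closing metathesis). The enol comes from methyl 3,3-dimethoxypropanoate (Claisen formylation, acetal hydrolysis).
5. Ring order: L (metathesis); a transient cyclobutane and a temporary hemiacetal ring H (key step); then A at the expense of L and H. Ring B is never built.

Key step: step 5

Numbering: O1 and C2–C8 as defined above are used for the same atoms in every intermediate.

Remark: the 1,5-dialdehyde from the key step is expected to rest as its cyclic hemiacetal (anomeric centre and enol geometry left open). The lactone is opened with water and not with the arylethanol, because an electron-rich 2-arylethanol, an aldehyde and acid together would drain into oxa-Pictet–Spengler isochroman formation.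

## Route

Step 1
Reactants: 1 (S)-but-3-en-2-ol; 2 but-3-enoic acid
Product: 3 (2S)-but-3-en-2-yl but-3-enoate
Conditions: DCC (1.1 equiv), DMAP (5 mol %), CH2Cl2, −10 to 0 °C
Reagents that add atoms: none
Why: Steglich esterification transfers the acyl group to the hydroxyl oxygen without breaking the carbinol C–O bond, so C2 stays S, and the small DMAP charge and low temperature keep the β,γ-alkene of the acid from moving into conjugation.

Step 2
Reactants: 3 (2S)-but-3-en-2-yl but-3-enoate
Product: 4 (6S)-6-methyl-3,6-dihydro-2H-pyran-2-one
Conditions: second-generation Grubbs catalyst (H2IMes)(PCy3)Cl2Ru=CHPh (2–3 mol %), 1,4-benzoquinone (10 mol %), CH2Cl2 (0.02 M), 40 °C; filtration through neutral silica, no base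
Reagents that add atoms: none
Why: Ring-closing metathesis of two monosubstituted alkenes to a six-membered β,γ-unsaturated lactone is driven by loss of ethene, benzoquinone intercepts ruthenium hydrides that would shift the C3=C4 alkene into conjugation, and the allylic stereocentre C2 takes no part.

Step 3
Reactants: 5 methyl 3,3-dimethoxypropanoate
Product: 6 sodium 2-(dimethoxymethyl)-3-methoxy-3-oxoprop-1-en-1-olate
Conditions: NaH (1.2 equiv), HCO2Me (excess), DME, rt to 45 °C; salt filtered off under N2
Reagents that add atoms: methyl formate, COC=O; sodium hydride, [Na+].[H-]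
Why: Crossed Claisen formylation works because methyl formate cannot enolise and the product is withdrawn from the equilibrium as its stabilised, poorly soluble sodium enolate.

Step 4
Reactants: 6 sodium 2-(dimethoxymethyl)-3-methoxy-3-oxoprop-1-en-1-olate
Product: 7 methyl diformylacetate, enol form (methyl 2-formyl-3-hydroxyprop-2-enoate)
Conditions: 1 M aq HCl, 0 °C to rt; CH2Cl2 extraction; bulb-to-bulb distillation
Reagents that add atoms: water, O
Why: Protonation of the enolate and acid-catalysed acetal hydrolysis unveil the second formyl group, and the tricarbonyl compound settles as the intramolecularly hydrogen-bonded enol that is the chromophore of the next step.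

Step 5
Reactants: 4 (6S)-6-methyl-3,6-dihydro-2H-pyran-2-one; 7 methyl diformylacetate (enol form)
Product: 10 methyl (4aR,8S,8aR)-1-hydroxy-8-methyl-6-oxo-4a,5,8,8a-tetrahydro-1H-pyrano[3,4-c]pyran-4-carboxylate, via photoadduct cyclobutanol 8 (not isolated), via ring-opened enol dialdehyde 9 (not isolated)
Conditions: hν (450 W medium-pressure Hg lamp, Corex filter, λ > 260 nm), degassed CH2Cl2, 0–5 °C, 7 added in portions; chromatography
Reagents that add atoms: none
Why: De Mayo reaction: only the hydrogen-bonded enol 7 absorbs under the filter, its excited state adds stepwise through a 1,4-biradical across the C3=C4 alkene of 4 to the cis-fused 2-hydroxycyclobutanecarbaldehyde 8, and ring strain drives a spontaneous retro-aldol cleavage to the 1,5-dialdehyde 9, the closest known case being the photoannulation of this same enol onto cyclopentenes and cyclohexadienes that opens classical iridoid syntheses. Two skeletal bonds result, C4–C5 and C3–CHO. As to rings, the cyclobutane closes by recombination of the biradical and is lost again, and 9 rests as hemiacetal 10 through reversible 6-exo-trig addition of the enol hydroxyl to the new formyl group, so no ring of the target is closed here. C3 and C4 are set together, because only the cis-fused bicyclo[4.2.0] closure is free of severe strain and both new bonds therefore lie on one face, the face anti to the methyl on the adjacent stereocentre C2, which places formyl trans to methyl and cis to the C5 arm on the lactone. The step also needs regiocontrol, for which the substrate offers a steric match (the fully substituted enol carbon bonds to C4, flanked by CH2, and the slim CHOH carbon bonds to C3, next to the methyl-bearing carbon), and the regioisomer and the syn-face adduct are to be removed by chromatography. The cyclic cis alkene cannot waste excitation by E/Z isomerisation, and the unconjugated lactone stays dark at these wavelengths.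

Step 6
Reactants: 10 methyl (4aR,8S,8aR)-1-hydroxy-8-methyl-6-oxo-4a,5,8,8a-tetrahydro-1H-pyrano[3,4-c]pyran-4-carboxylate
Product: 12 2-[(2S,3R,4R)-3-formyl-5-(methoxycarbonyl)-2-methyl-3,4-dihydro-2H-pyran-4-yl]acetic acid, via open hydroxy acid 11 (not isolated)
Conditions: 1 M aq HCl–THF (1:1), 23 °C; chromatography, recovered 10 resubmitted
Reagents that add atoms: water, O
Why: Acid-catalysed acyl–oxygen hydrolysis of the δ-lactone (C8–O1) frees the C2 hydroxyl in 11, which adds 6-exo-trig to the formylacetate carbon C6 exposed by ring–chain tautomerism of the hemiacetal and loses water to the push–pull β-alkoxyacrylate of ring A (vinylogous esterification), a sink because an unstrained s-cis enol ether replaces a lactone locked in the disfavoured E ester geometry; no bond at C2, C3 or C4 is broken, so all three configurations carry over.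

Step 7
Reactants: 12 2-[(2S,3R,4R)-3-formyl-5-(methoxycarbonyl)-2-methyl-3,4-dihydro-2H-pyran-4-yl]acetic acid; 13 hydroxytyrosol
Product: 14 methyl (2S,3R,4R)-4-{2-[2-(3,4-dihydroxyphenyl)ethoxy]-2-oxoethyl}-3-formyl-2-methyl-3,4-dihydro-2H-pyran-5-carboxylate (target)
Conditions: PPh3 (1.3 equiv), DIAD (1.3 equiv, added last, dropwise), THF, 0 °C to rt
Reagents that add atoms: none
Why: In this Mitsunobu esterification the carboxylic acid is by far the most acidic partner and the primary alcohol is the only hydroxyl whose alkoxyphosphonium ion is open to SN2 attack, so the phenethyl ester forms without catechol protection under near-neutral conditions that spare the β-alkoxy aldehyde from retro-oxa-Michael opening, and no stereocentre is touched.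

## Compound list

1 | (S)-but-3-en-2-ol | C[C@H](O)C=C | starting material
2 | but-3-enoic acid | C=CCC(=O)O | starting material
3 | (2S)-but-3-en-2-yl but-3-enoate | C[C@H](OC(=O)CC=C)C=C | intermediate
4 | (6S)-6-methyl-3,6-dihydro-2H-pyran-2-one | C[C@@H]1OC(=O)CC=C1 | intermediate
5 | methyl 3,3-dimethoxypropanoate | COC(OC)CC(=O)OC | starting material
6 | sodium 2-(dimethoxymethyl)-3-methoxy-3-oxoprop-1-en-1-olate | COC(OC)C(=C[O-])C(=O)OC.[Na+] | intermediate
7 | methyl diformylacetate, enol form (methyl 2-formyl-3-hydroxyprop-2-enoate) | COC(=O)C(C=O)=CO | intermediate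
8 | methyl 7-formyl-8-hydroxy-2-methyl-4-oxo-3-oxabicyclo[4.2.0]octane-7-carboxylate, (2S), cis-fused, cyclobutane anti to the methyl, carbinol and quaternary centres open | C[C@@H]1OC(=O)C[C@@H]2[C@H]1C(O)C2(C=O)C(=O)OC | intermediate
9 | methyl 2-[(2S,3R,4R)-3-formyl-2-methyl-6-oxooxan-4-yl]-3-hydroxyprop-2-enoate | C[C@@H]1OC(=O)C[C@@H](C(=CO)C(=O)OC)[C@H]1C=O | intermediate
10 | methyl (4aR,8S,8aR)-1-hydroxy-8-methyl-6-oxo-4a,5,8,8a-tetrahydro-1H-pyrano[3,4-c]pyran-4-carboxylate (hemiacetal form of 9, C1 open) | C[C@@H]1OC(=O)C[C@H]2C(C(=O)OC)=COC(O)[C@@H]12 | intermediate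
11 | (3R,4R,5S)-4-formyl-5-hydroxy-3-(3-hydroxy-1-methoxy-1-oxoprop-2-en-2-yl)hexanoic acid | C[C@H](O)[C@H](C=O)[C@@H](CC(=O)O)C(=CO)C(=O)OC | intermediate
12 | 2-[(2S,3R,4R)-3-formyl-5-(methoxycarbonyl)-2-methyl-3,4-dihydro-2H-pyran-4-yl]acetic acid | COC(=O)C1=CO[C@@H](C)[C@H](C=O)[C@H]1CC(=O)O | intermediate
13 | hydroxytyrosol, 4-(2-hydroxyethyl)benzene-1,2-diol | OCCc1ccc(O)c(O)c1 | starting material
14 | methyl (2S,3R,4R)-4-{2-[2-(3,4-dihydroxyphenyl)ethoxy]-2-oxoethyl}-3-formyl-2-methyl-3,4-dihydro-2H-pyran-5-carboxylate | COC(=O)C1=CO[C@@H](C)[C@H](C=O)[C@H]1CC(=O)OCCc1ccc(O)c(O)c1 | target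

## Step count and risks

Total step count: 7
Longest linear sequence: 5 steps (1, 2, 5, 6, 7; the branch 3, 4, 5, 6, 7 is equally long)

**Steps most likely to fail**

**Step 5.** Several things may go wrong:
- Regiochemical and facial discrimination may be weak on the nearly flat lactone ring.
- The excited carbonyl may abstract hydrogen from the doubly activated C7 methylene.
- Self-decay of the enol may outrun addition.

The fallback sets out from 7 and comes back at 10. It runs the photoannulation on a cyclopentene, the substrate class on which it is established, and inserts the lactone oxygen afterwards.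
- Sodium cyclopentadienide NaC5H5 and MeI at low temperature give 5-methylcyclopenta-1,3-diene F1.
- F1 is hydroborated cold, before 1,5-hydrogen shift. The enantiomer of diisopinocampheylborane is chosen that leads, after H2O2/NaOH, to (1S,2S)-2-methylcyclopent-3-en-1-ol F2.
- Irradiation of F2 with 7 should give the cis-fused cyclopenta[c]pyran lactol F3, with the pyran ring anti to the allylic methyl.
- MeOH with catalytic camphorsulfonic acid converts F3 into the methyl acetal F4.
- Dess–Martin periodinane oxidises the ring carbinol to the ketone F5.
- Baeyer–Villiger oxidation (mCPBA, NaHCO3, CH2Cl2) moves the more substituted, methyl-bearing carbon onto oxygen with retention and gives the lactone acetal F6.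
- Dilute aqueous acid in THF cleaves the acetal of F6 and returns 10.

**Step 6.** The lactone–hydroxy acid equilibrium in water may lie too far on the lactone side, so that the ring switch stalls. β-Elimination of the carboxylate from the open aldehyde, followed by unselective oxa-Michael re-closure, may also erode C2.

The fallback sets out from 10 and comes back at 12.
- The lactone is opened by mass action under anhydrous conditions in allyl alcohol as solvent with catalytic camphorsulfonic acid at rt. The carboxyl group ends capped and cannot re-lactonise, and the absence of water favours the condensation.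
- A short wash with dilute aqueous acid returns any diallyl acetal to the aldehyde and gives the allyl ester of the pyran acid F7.
- Allyl transfer with the zerovalent palladium complex Pd(PPh3)4 (catalytic) to sodium 4-methylbenzenesulfinate in THF, then acidification, frees 12 under neutral conditions.

**Step 7.** The free catechol may interfere with the redox couple through oxidation by the azodicarboxylate, phosphorane formation or phenol O-alkylation. Isochroman formation between hydroxytyrosol and the formyl group may also occur while both wait in solution.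

The fallback sets out from 13 and comes back at 14 through a silyl protecting-group detour.
- TBSCl and imidazole in DMF give the tris(silyl) ether F8.
- Catalytic camphorsulfonic acid in MeOH/CH2Cl2 at 0 °C removes only the acid-labile primary alkyl silyl ether and gives 2-[3,4-bis(tert-butyldimethylsilyloxy)phenyl]ethanol F9.
- Mitsunobu coupling of F9 with 12 gives the bis(silyl) ether of the target F10.
- TBAF buffered with acetic acid in THF at 0 °C cleaves the two aryl silyl ethers without exposing the β-alkoxy aldehyde to base and gives 14.

## Further compounds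

F1 | step 5 | 5-methylcyclopenta-1,3-diene | CC1C=CC=C1
F2 | step 5 | (1S,2S)-2-methylcyclopent-3-en-1-ol | C[C@@H]1[C@@H](O)CC=C1
F3 | step 5 | methyl 1,6-dihydroxy-7-methyl-1,4a,5,6,7,7a-hexahydrocyclopenta[c]pyran-4-carboxylate, cis-fused, pyran ring anti to methyl | C[C@@H]1[C@@H](O)C[C@H]2C(C(=O)OC)=COC(O)[C@@H]12
F4 | step 5 | methyl 6-hydroxy-1-methoxy-7-methyl-1,4a,5,6,7,7a-hexahydrocyclopenta[c]pyran-4-carboxylate | C[C@@H]1[C@@H](O)C[C@H]2C(C(=O)OC)=COC(OC)[C@@H]12
F5 | step 5 | methyl 1-methoxy-7-methyl-6-oxo-1,4a,5,6,7,7a-hexahydrocyclopenta[c]pyran-4-carboxylate | C[C@@H]1C(=O)C[C@H]2C(C(=O)OC)=COC(OC)[C@@H]12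
F6 | step 5 | methyl (4aR,8S,8aR)-1-methoxy-8-methyl-6-oxo-4a,5,8,8a-tetrahydro-1H-pyrano[3,4-c]pyran-4-carboxylate | C[C@@H]1OC(=O)C[C@H]2C(C(=O)OC)=COC(OC)[C@@H]12
F7 | step 6 | methyl (2S,3R,4R)-3-formyl-2-methyl-4-[2-oxo-2-(prop-2-enyloxy)ethyl]-3,4-dihydro-2H-pyran-5-carboxylate | COC(=O)C1=CO[C@@H](C)[C@H](C=O)[C@H]1CC(=O)OCC=C
F8 | step 7 | tris(tert-butyldimethylsilyl) ether of hydroxytyrosol | CC(C)(C)[Si](C)(C)OCCc1ccc(O[Si](C)(C)C(C)(C)C)c(O[Si](C)(C)C(C)(C)C)c1
F9 | step 7 | 2-[3,4-bis(tert-butyldimethylsilyloxy)phenyl]ethanol | OCCc1ccc(O[Si](C)(C)C(C)(C)C)c(O[Si](C)(C)C(C)(C)C)c1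
F10 | step 7 | bis(tert-butyldimethylsilyl) ether of the target | COC(=O)C1=CO[C@@H](C)[C@H](C=O)[C@H]1CC(=O)OCCc1ccc(O[Si](C)(C)C(C)(C)C)c(O[Si](C)(C)C(C)(C)C)c1
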